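The runs were generated by integration with constants of no real substance.

How much substrate, target and isomer of the product stand in the flask at 8.0 h, with 0.260 M of partner on 0.13 M of substrate?

* amount of target in the flask at 8.0 h, in percent of the substrate charged
* amount of substrate in the flask at 8.0 h, in percent of the substrate charged
* amount of isomer of the product in the flask at 8.0 h, in percent of the substrate charged

in all of them: free catalyst 0.99 mM
- north-west: substrate 0.065 M; partner 0.26 M (in portions, 4); run made earlier; portions every 30 min
- south-east: substrate 0.098 M; partner 0.26 M (in portions, 4); run made earlier; portions every 30 min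
- east: substrate 0.13 M; partner 0.39 M (in portions, 4); run made earlier; portions every 30 min
- flask: substrate 0.13 M; partner 0.260 M (in portions, 4); the portions of partner follow each other after 30 min, the first at the start; time 8.0 h

| run | time / h | target / % | substrate / % | isomer of the product / % |
|---|---|---|---|---|
| north-west | 0.333 | 3 | 96 | 0 |
| north-west | 1.00 | 14 | 82 | 3 |
| north-west | 1.50 | 26 | 71 | 8 |
| north-west | 2.50 | 33 | 47 | 17 |
| north-west | 4.00 | 38 | 30 | 26 |
| north-west | 5.00 | 38 | 30 | 36 |
| south-east | 0.833 | 10 | 88 | 2 |
| south-east | 1.50 | 22 | 70 | 8 |
| south-east | 2.50 | 32 | 47 | 18 |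
| south-east | 3.00 | 38 | 46 | 19 |
| south-east | 4.00 | 34 | 37 | 28 |
| south-east | 5.00 | 37 | 30 | 36 |
| east | 1.00 | 20 | 76 | 3 |
| east | 2.00 | 39 | 45 | 15 |
| east | 3.00 | 44 | 32 | 28 |
| east | 4.00 | 41 | 25 | 34 |
| east | 5.00 | 41 | 20 | 37 |

(each reading ± 1.5 percentage points)

- the analysis behind the earlier runs scatters by 1.5 percentage points, standard deviation

I climb the ladder of times in the runs from the quick end. The partner is all in after 1.50 h, sooner than the substrate of the north-west run reaches 47% at 2.50 h. Later, at 4.00 h, the target of that run reads 38%, and it reads the same at 5.00 h, while its isomer climbs to 36%.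

On the last rung I follow one number, the conversion quotient Γ, a reaction quotient: ([target] + [isomer]) / ([substrate][partner]). I assume one partner per substrate converted and count target plus isomer as the substrate converted, so [partner] is its whole charge minus a correction, that converted substrate. At 5.00 h the north-west, south-east and east runs read 10.9 L mol⁻¹, 12.2 L mol⁻¹ and 14.0 L mol⁻¹, on average 12.4 L mol⁻¹. At 4.00 h their average reads 9.91 L mol⁻¹. Carrying that rise straight on to 8.0 h gives Γ = 19.7 L mol⁻¹. Solving this for the flask, with its own correction to [partner], I commit to 24.0% substrate.

The forecast gives 37% target, 20% substrate and 43% isomer, holding of the flask, with the north-west and south-east runs in view, that “it should track those runs”; its substrate lies 4 percentage points below mine.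

The flask gives 30.4% target, 26.3% substrate and 43.1% isomer.

    substrate + partner ⇌ target (K = 8.00 L mol⁻¹, k = 2.10 L mol⁻¹ h⁻¹)
    substrate + partner ⇌ isomer of the product (K = 16.0 L mol⁻¹, k = 0.170 L mol⁻¹ h⁻¹)
    target + free catalyst ⇌ isomer of the product + free catalyst, rate k3*[free catalyst]*[target] forward; the back reaction follows from the equilibrium constant (k = 320 L mol⁻¹ h⁻¹)
    substrate + free catalyst → spent catalyst (k = 0.640 L mol⁻¹ h⁻¹)

With that substrate, Γ of the flask at 8.0 h comes to 17.1 L mol⁻¹, lower than the 19.7 L mol⁻¹ I carried. Now take the neighbouring flask, with 0.033 M of substrate and the same partner charge and time. Solved with 17.1 L mol⁻¹ for this smaller substrate charge, Γ gives 20.0% substrate. The neighbouring flask holds 19.0% substrate, with 89.7% of its partner charge left, against 63.2% in the flask.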